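At 2.5 d, the time of reading, I want [target] along the row of rising charge, with the catalyst a fixed share of each charge.

| flask | substrate | free catalyst | remark | time |
|---|---|---|---|---|
| Wednesday's | 0.18 M | 5 mol% | run made earlier |  |
| Thursday's | 0.36 M | 5 mol% | run made earlier |  |
| Friday's | 0.69 M | 5 mol% | run made earlier |  |
| theta | 0.20 M | 5 mol% |  | 2.5 d |
| epsilon | 0.30 M | 5 mol% |  | 2.5 d |
| alpha | 0.50 M | 5 mol% |  | 2.5 d |
| beta | 0.80 M | 5 mol% |  | 2.5 d |

| run | time / d | target / % | substrate / % |
|---|---|---|---|
| Wednesday's | 0.208 | 3.9 | 94.8 |
| Wednesday's | 0.417 | 9.9 | 87.0 |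
| Wednesday's | 0.625 | 15.6 | 82.2 |
| Wednesday's | 1.25 | 24.6 | 71.6 |
| Wednesday's | 2.50 | 37.0 | 48.9 |
| Thursday's | 0.208 | 9.2 | 88.7 |
| Thursday's | 0.417 | 19.6 | 79.3 |
| Thursday's | 0.625 | 24.1 | 71.3 |
| Thursday's | 1.25 | 36.2 | 51.1 |
| Thursday's | 2.50 | 41.6 | 24.1 |
| Friday's | 0.208 | 18.9 | 81.4 |
| Friday's | 0.417 | 30.0 | 66.8 |
| Friday's | 0.625 | 35.3 | 52.8 |
| Friday's | 1.25 | 38.0 | 25.9 |
| Friday's | 2.50 | 24.3 | 7.6 |

(standard deviation of a reading: 1 percentage point)

- [target] at the end for theta, epsilon, alpha, beta, in this order
- how the row runs (rises all the way / falls all the way / hardly changes / rises, then falls / falls, then rises)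

- "hardly changes" means that all values lie within two and a half points (for a concentration: within two and a half percent of the largest)

1. I call charge times time the dose. Wednesday's end, Thursday's 1.25 d and Friday's 0.625 d have doses 648 M·min, 648 M·min and 621 M·min, and read target 37.0 %, 36.2 % and 35.3 %. So, at the fixed loading of 5 mol%, I read yield as a function of dose, and [target] as charge times yield.

2. Turned round: the row rises all the way only if beta stands above alpha, so beta's yield must exceed alpha's times 0.625.

3. Alpha's dose, 1800 M·min, lies inside Friday's last interval, and the straight chord there gives 31.8 %. The chord errs low: at Thursday's end it gives 37.4 %, but the reading is 41.6 %. So by the chord beta needs 19.9 %, and more if the chord errs low at alpha as well.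

4. Over that interval, substrate falls 18 percentage points and target falls 14 points. If substrate becomes target, target loses their sum. Dividing by mean target and by the dose interval gives, as a reading, the loss constant, target lost per unit of target per unit of dose, a pseudo-first-order constant on the dose scale: 0.0496 L mol⁻¹ h⁻¹. Substrate's own constant reads 0.0592 L mol⁻¹ h⁻¹.

5. One step from Friday's end to beta's dose gives 19.3 %, less than the 19.9 % required. The gap lies within one reading's scatter, but a chord that errs low at alpha as well widens it. My beta is 0.154 M, and the row rises, then falls.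

6. The forecast, on the ground that “k is proportional to charge”, gives 0.077 M, 0.122 M, 0.17 M, 0.153 M: rises, then falls.

7. The flask gives 0.0775 M, 0.122 M, 0.168 M, 0.151 M: rises, then falls.

    substrate + free catalyst ⇌ catalyst intermediate (K = 1.20 L mol⁻¹, k = 1.60 L mol⁻¹ h⁻¹)
    catalyst intermediate → free catalyst + target (k = 7.50 h⁻¹)
    free catalyst + target → free catalyst + over-reaction product (k = 1.10 L mol⁻¹ h⁻¹)

Beta holds 18.9 % target at the end, against my 19.3 %. On a second flask, theta at 25.0 d, the loss constant carried from Friday's end gives 0.492 %, and theta holds 0.580 %. In theta at the end, free catalyst has a half-life of 0.20 d by the forward binding step alone, longer than the 0.092 h of catalyst intermediate going on to target. Free catalyst, the resting state, stands there at 98.4 % of the catalyst charged, and catalyst intermediate at 1.61 %.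

All runs come from a simulation on assumed constants; the scatter is artificial.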